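**Retrosynthetic overview**
1. Target 10 ← removal of the N-Boc group from 9.
2. 9 ← Suzuki–Miyaura disconnection of the (plain indol-3-yl)–aryl bond: aryl bromide 7 + commercial N-Boc-indol-3-yl boronate 8.
3. 7 ← proposed new direct C3–H arylation: 5-prenylindole 5 (as its N-magnesium salt 6) + dibromide 2 in excess (single coupling).
4. 5 ← linear-selective Suzuki prenylation of 5-bromoindole 3 with prenyl-Bpin 4; 2 ← twofold bromination of 1,2,4,5-tetramethoxybenzene 1.
5. No ring is formed: the central benzene ring and both indole ring systems are bought intact; bond order is C5–prenyl, then aryl–(prenylindole), then aryl–(indole).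

Assumption: the target has no stereocentre and no stereogenic double bond (the prenyl alkene carries two methyl groups), so the given SMILES defines the single species to be made and no stereocontrol is needed.

**Step 1**
Reactants: 1 1,2,4,5-tetramethoxybenzene
Product: 2 1,4-dibromo-2,3,5,6-tetramethoxybenzene
Conditions: Br2 (2.2 equiv), CH2Cl2, 0 °C → rt; aq. Na2S2O3 wash
Reagents that add atoms: bromine, BrBr
Why: Twofold electrophilic aromatic bromination; the only two free positions of this very electron-rich arene are each activated by two ortho methoxy groups, so both are brominated and no regioisomer is possible.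

**Step 2**
Reactants: 3 5-bromo-1H-indole; 4 prenylboronic acid pinacol ester
Product: 5 5-(3-methylbut-2-en-1-yl)-1H-indole (5-prenylindole)
Conditions: Pd2(dba)3 (1 mol %), t-BuXPhos (4 mol %), aq. K3PO4 (3 equiv), MeCN, 70 °C
Reagents that add atoms: none
Why: Ligand-controlled Suzuki–Miyaura coupling of an allylboronate, in which the bulky di-tert-butyl biarylphosphine makes the allylpalladium intermediate couple through its unhindered primary terminus to give the linear prenyl product (not the 1,1-dimethylallyl isomer), and the aqueous phosphate conditions tolerate the free N–H.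

**Step 3**
Reactants: 5 5-(3-methylbut-2-en-1-yl)-1H-indole; 2 1,4-dibromo-2,3,5,6-tetramethoxybenzene
Product: 7 3-(4-bromo-2,3,5,6-tetramethoxyphenyl)-5-(3-methylbut-2-en-1-yl)-1H-indole, via 5-prenylindol-1-ylmagnesium chloride 6 (not isolated)
Conditions: MeMgCl (1.05 equiv), TMEDA (1.2 equiv), THF, 0 °C → rt; then 2 (3 equiv), Pd(OAc)2 (5 mol %), SPhos (10 mol %), THF/toluene, 85 °C; aq. NH4Cl (excess 2 recovered by chromatography)
Reagents that add atoms: none
Why: Proposed new method: zerovalent palladium/SPhos inserts into one C–Br bond of 2, the magnesium indolide 6 attacks the arylpalladium bromide through C3 in an aza-enolate-type transmetalation (N-arylation is disfavoured by the hard N–Mg bond and by the two ortho methoxy groups), a second indolide removes the C3–H of the 3H-indol-3-yl(aryl)palladium species with the proton ending on nitrogen, and ligand-accelerated reductive elimination forms the hindered aryl–C3 bond, the threefold excess of 2 holding the reaction at mono-coupling; the closest known reaction type is the palladium-catalysed direct C3 arylation of N-magnesiated or N–H indoles with unhindered aryl halides (and the α-arylation of aza-enolates), which has not been shown for di-ortho-alkoxy aryl dibromides, with dialkylbiarylphosphine ligands or as a selective single coupling of a dihalide.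

**Step 4**
Reactants: 7 3-(4-bromo-2,3,5,6-tetramethoxyphenyl)-5-(3-methylbut-2-en-1-yl)-1H-indole; 8 tert-butyl 3-(4,4,5,5-tetramethyl-1,3,2-dioxaborolan-2-yl)indole-1-carboxylate
Product: 9 tert-butyl 3-[2,3,5,6-tetramethoxy-4-[5-(3-methylbut-2-en-1-yl)-1H-indol-3-yl]phenyl]indole-1-carboxylate
Conditions: 8 (1.8 equiv), Pd(OAc)2 (5 mol %), SPhos (10 mol %), K3PO4 (3 equiv), toluene/H2O (10:1), 90 °C
Reagents that add atoms: none
Why: Suzuki–Miyaura coupling with the Pd/SPhos system suited to di-ortho-substituted, electron-rich aryl bromides; the N-Boc group slows protodeboronation of the indol-3-ylboronate and its excess covers the loss, the free N–H and the trisubstituted alkene of 7 are inert here, and any Boc loss in the pot is harmless because step 5 removes the group anyway.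

**Step 5**
Reactants: 9 tert-butyl 3-[2,3,5,6-tetramethoxy-4-[5-(3-methylbut-2-en-1-yl)-1H-indol-3-yl]phenyl]indole-1-carboxylate
Product: 10 3-[4-(1H-indol-3-yl)-2,3,5,6-tetramethoxyphenyl]-5-(3-methylbut-2-en-1-yl)-1H-indole (target, CNP0306547.0)
Conditions: K2CO3 (3 equiv), MeOH/THF (3:1), 60 °C
Reagents that add atoms: none
Why: Base-mediated methanolysis of the indole N-carbamate (acyl substitution with the indolide as leaving group) removes Boc without acid, so the acid-sensitive prenyl alkene, the four aryl methyl ethers and both indoles survive.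

**Compound list**
1 | 1,2,4,5-tetramethoxybenzene | COc1cc(OC)c(OC)cc1OC | starting material
2 | 1,4-dibromo-2,3,5,6-tetramethoxybenzene | COc1c(Br)c(OC)c(OC)c(Br)c1OC | intermediate
3 | 5-bromo-1H-indole | Brc1ccc2[nH]ccc2c1 | starting material
4 | prenylboronic acid pinacol ester, 4,4,5,5-tetramethyl-2-(3-methylbut-2-en-1-yl)-1,3,2-dioxaborolane | CC(C)=CCB1OC(C)(C)C(C)(C)O1 | starting material
5 | 5-(3-methylbut-2-en-1-yl)-1H-indole (5-prenylindole) | CC(C)=CCc1ccc2[nH]ccc2c1 | intermediate
6 | [5-(3-methylbut-2-en-1-yl)indol-1-yl]magnesium chloride (5-prenylindol-1-ylmagnesium chloride, not isolated) | CC(C)=CCc1ccc2c(c1)ccn2[Mg]Cl | intermediate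
7 | 3-(4-bromo-2,3,5,6-tetramethoxyphenyl)-5-(3-methylbut-2-en-1-yl)-1H-indole | COc1c(OC)c(-c2c[nH]c3ccc(CC=C(C)C)cc23)c(OC)c(OC)c1Br | intermediate
8 | tert-butyl 3-(4,4,5,5-tetramethyl-1,3,2-dioxaborolan-2-yl)indole-1-carboxylate | CC(C)(C)OC(=O)n1cc(B2OC(C)(C)C(C)(C)O2)c2ccccc12 | starting material
9 | tert-butyl 3-[2,3,5,6-tetramethoxy-4-[5-(3-methylbut-2-en-1-yl)-1H-indol-3-yl]phenyl]indole-1-carboxylate | COc1c(OC)c(-c2c[nH]c3ccc(CC=C(C)C)cc23)c(OC)c(OC)c1-c1cn(C(=O)OC(C)(C)C)c2ccccc12 | intermediate
10 | 3-[4-(1H-indol-3-yl)-2,3,5,6-tetramethoxyphenyl]-5-(3-methylbut-2-en-1-yl)-1H-indole | COc1c(OC)c(-c2c[nH]c3ccc(CC=C(C)C)cc23)c(OC)c(OC)c1-c1c[nH]c2ccccc12 | target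

**Step count and risks**
Total step count: 5. Longest linear sequence: 4 steps (3 → 5 → 7 → 9 → 10, or equally 1 → 2 → 7 → 9 → 10).

The three steps most likely to fail:

Step 3, the proposed new C3–H arylation. Its risks are N-arylation in place of C3-arylation, double coupling of the dibromide, and slow turnover once the magnesium sits on the product. The fallback uses known chemistry only, sets out from 5 and comes back at 7. Boc2O and DMAP in MeCN give tert-butyl 5-(3-methylbut-2-en-1-yl)indole-1-carboxylate F1. Iridium-catalysed C–H borylation, which is C3-selective for N-Boc indoles ([Ir(OMe)(cod)]2, 4,4'-di-tert-butyl-2,2'-bipyridine, B2pin2, hexane, 60 °C), gives tert-butyl 5-(3-methylbut-2-en-1-yl)-3-(4,4,5,5-tetramethyl-1,3,2-dioxaborolan-2-yl)indole-1-carboxylate F2. Suzuki–Miyaura coupling of this boronate with 2 (3 equiv; Pd(OAc)2, SPhos, K3PO4, toluene/H2O, 90 °C) gives tert-butyl 3-(4-bromo-2,3,5,6-tetramethoxyphenyl)-5-(3-methylbut-2-en-1-yl)indole-1-carboxylate F3. K2CO3 in MeOH/THF at 60 °C then removes the Boc group and returns 7.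

Step 2, the linear-selective prenyl coupling. Its risks are formation of the branched 1,1-dimethylallyl isomer and protodeboronation of the allylboronate. The fallback replaces the palladium coupling by an organolithium alkylation on a protected indole, sets out from 3 and comes back at 5. NaH then i-Pr3SiCl in THF give 5-bromo-1-(triisopropylsilyl)indole F4. Bromine–lithium exchange with t-BuLi (2.1 equiv, THF, −78 °C) gives [1-(triisopropylsilyl)indol-5-yl]lithium F5. Prenyl bromide alkylates it by SN2 attack at the primary carbon (−78 °C → rt) to give 5-(3-methylbut-2-en-1-yl)-1-(triisopropylsilyl)indole F6. Bu4NF in THF removes the silyl group and returns 5.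

Step 4, the hindered Suzuki coupling. Its risks are protodeboronation of the indol-3-ylboronate and slow transmetalation onto the di-ortho-methoxy arylpalladium species. The fallback gives up boron and the Boc group for a zinc nucleophile carrying a sulfonyl group, sets out from 7 and comes back at 10. Zinc insertion (Zn dust, LiCl, THF, 25–50 °C) into commercial 3-iodo-1-(phenylsulfonyl)indole gives [1-(phenylsulfonyl)indol-3-yl]zinc iodide F7. Negishi coupling of this reagent (2.5 equiv, which also covers the free N–H) with 7 (Pd(OAc)2, SPhos, THF, 60 °C) gives 3-[2,3,5,6-tetramethoxy-4-[5-(3-methylbut-2-en-1-yl)-1H-indol-3-yl]phenyl]-1-(phenylsulfonyl)indole F8. KOH in MeOH/THF at 65 °C cleaves the sulfonamide and gives 10.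

**Further compounds**
F1 | step 3 | tert-butyl 5-(3-methylbut-2-en-1-yl)indole-1-carboxylate | CC(C)=CCc1ccc2c(c1)ccn2C(=O)OC(C)(C)C
F2 | step 3 | tert-butyl 5-(3-methylbut-2-en-1-yl)-3-(4,4,5,5-tetramethyl-1,3,2-dioxaborolan-2-yl)indole-1-carboxylate | CC(C)=CCc1ccc2c(c1)c(B1OC(C)(C)C(C)(C)O1)cn2C(=O)OC(C)(C)C
F3 | step 3 | tert-butyl 3-(4-bromo-2,3,5,6-tetramethoxyphenyl)-5-(3-methylbut-2-en-1-yl)indole-1-carboxylate | COc1c(OC)c(-c2cn(C(=O)OC(C)(C)C)c3ccc(CC=C(C)C)cc23)c(OC)c(OC)c1Br
F4 | step 2 | 5-bromo-1-(triisopropylsilyl)indole | CC(C)[Si](C(C)C)(C(C)C)n1ccc2cc(Br)ccc12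
F5 | step 2 | [1-(triisopropylsilyl)indol-5-yl]lithium | [Li]c1ccc2c(c1)ccn2[Si](C(C)C)(C(C)C)C(C)C
F6 | step 2 | 5-(3-methylbut-2-en-1-yl)-1-(triisopropylsilyl)indole | CC(C)=CCc1ccc2c(c1)ccn2[Si](C(C)C)(C(C)C)C(C)C
F7 | step 4 | [1-(phenylsulfonyl)indol-3-yl]zinc iodide | I[Zn]c1cn(S(=O)(=O)c2ccccc2)c2ccccc12
F8 | step 4 | 3-[2,3,5,6-tetramethoxy-4-[5-(3-methylbut-2-en-1-yl)-1H-indol-3-yl]phenyl]-1-(phenylsulfonyl)indole | COc1c(OC)c(-c2c[nH]c3ccc(CC=C(C)C)cc23)c(OC)c(OC)c1-c1cn(S(=O)(=O)c2ccccc2)c2ccccc12
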